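## Retrosynthetic overview
1. Target 22 comes from 21 by removing the di-tert-butylsilylene (DTBS) group. The C11 acetate and C7 isovalerate are installed last, on the bis-TBS lactol acylal 18.
2. The dihydropyran (C1–O2–C3=C4) is closed late. An acid-mediated dienolisation and oxa-cyclisation of the 1,5-dialdehyde 16 gives the 2H-pyran lactol 17. 16 comes from the C5 ketone 11 by HWE olefination and redox steps.
3. The cyclopentane is present from the start, in commercial (S)-4-OTBS-cyclopentenone (1). The single C7 stereocentre controls C8 through anti-epoxidation and SmI2 opening of enone 7. C9 is set thermodynamically.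
4. Ring order: cyclopentane first, pyran second.

**Assumptions:**
- Iridoid numbering is used throughout: C1 acylal, O2, C3=C4, C5=C6, C7 OiVal, C8 quaternary, C10 CH2OH, C11 CH2OAc.
- Stannane 3 is made in one step from commercial Bu3SnCH2OH with PMBCl/NaH. Phosphonate 12 is made in two steps from triethyl phosphonoacetate (HCHO, then TBSCl). Both are treated as building blocks.

## Route

**Step 1**
Reactants: 1 (S)-4-OTBS-cyclopent-2-en-1-one
Product: 2 (S)-4-OTBS-2-iodocyclopent-2-en-1-one (C9–I)
Conditions: I2, pyridine, CH2Cl2, 0 °C → rt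
Reagents that add atoms: iodine, II
Why: Johnson α-iodination of the enone; the C7 stereocentre is untouched.

**Step 2**
Reactants: 2, 3 (Bu3SnCH2OPMB)
Product: 4 (S)-4-OTBS-2-(PMB-oxymethyl)cyclopent-2-en-1-one (C1 introduced as CH2OPMB)
Conditions: Pd(PPh3)4, CuI, LiCl, DMF, 60 °C
Reagents that add atoms: none beyond 3
Why: Stille coupling at the vinyl iodide attaches C1.

**Step 3**
Reactants: 4, 5 (Me2(iPrO)SiCH2MgCl)
Product: 6 TMS enol ether of the 1,4-adduct (C10 introduced as CH2Si)
Conditions: 5, CuI (cat.), THF, –40 °C; then TMSCl, Et3N, –78 °C → rt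
Reagents that add atoms: chlorotrimethylsilane, C[Si](C)(C)Cl
Why: Cu-catalysed 1,4-addition at C8 trans to the C7 OTBS; the enolate is trapped regiospecifically. The new C8 centre is temporary.

**Step 4**
Reactants: 6
Product: 7 tetrasubstituted enone (C8=C9)
Conditions: Pd(OAc)2 (1.1 equiv), MeCN, rt
Reagents that add atoms: none
Why: Saegusa–Ito oxidation regenerates the enone and erases the C8 stereocentre, leaving only C7.

**Step 5**
Reactants: 7
Product: 8 C8–C9 α,β-epoxy ketone
Conditions: t-BuOOH, Triton B (cat.), THF, 0 °C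
Reagents that add atoms: tert-butyl hydroperoxide, CC(C)(C)OO
Why: Weitz–Scheffer nucleophilic epoxidation occurs on the face anti to the γ-OTBS (C7–O up), so the epoxide O is down. This fixes C8: O down, C10 up.

**Step 6**
Reactants: 8
Product: 9 C5 ketone with C8–OH (down), C10 CH2Si (up), C9–H
Conditions: SmI2 (2.5 equiv), THF/MeOH, –78 °C; then Et3N, rt, 1 h
Reagents that add atoms: none
Why: SmI2 cleaves the α-carbon C9–O bond of the α,β-epoxy ketone and keeps the C8–O bond. Et3N then equilibrates the enolisable C9, putting C1 trans to C10 and away from the C7 OTBS, which is the target configuration.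

**Step 7**
Reactants: 9
Product: 10 C8(OH)(C10H2OH) diol
Conditions: 30% H2O2, KF, KHCO3, THF/MeOH, rt
Reagents that add atoms: hydrogen peroxide, OO
Why: Tamao–Fleming oxidation converts CH2–Si to CH2–OH with no change at the stereocentres.

**Step 8**
Reactants: 10
Product: 11 DTBS-protected C8/C10 diol
Conditions: tBu2Si(OTf)2, 2,6-lutidine, DMF, –20 °C → rt
Reagents that add atoms: di-tert-butylsilyl bis(triflate), CC(C)(C)[Si](OS(=O)(=O)C(F)(F)F)(OS(=O)(=O)C(F)(F)F)C(C)(C)C
Why: The cyclic silylene blocks the tertiary OH (preventing retro-aldol) and the C10 OH. It survives the later TBS removal and is removed in the last step.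

**Step 9**
Reactants: 11, 12 ((EtO)2P(O)CH(CH2OTBS)CO2Et)
Product: 13 enoate C5=C4(CH2OTBS)CO2Et (E/Z mixture)
Conditions: 12, LiCl, DBU, MeCN, rt
Reagents that add atoms: none beyond 12
Why: Masamune–Roush HWE olefination adds C4, C3 and C11 at the C5 ketone under mild base. Both alkene isomers later converge through the dienol (step 13).

**Step 10**
Reactants: 13
Product: 14 C1 primary alcohol
Conditions: DDQ, CH2Cl2/pH 7 buffer, 0 °C
Reagents that add atoms: none
Why: Oxidative PMB cleavage; silyl groups and the enoate are untouched.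

**Step 11**
Reactants: 14
Product: 15 diol (C1–OH, C3–OH)
Conditions: DIBAL-H (3.5 equiv), CH2Cl2, –78 °C
Reagents that add atoms: none
Why: 1,2-reduction of the conjugated ester to the allylic alcohol. No other esters are present yet, which is why the acyl groups are added last.

**Step 12**
Reactants: 15
Product: 16 dialdehyde (C1 CHO, C3 CHO enal)
Conditions: Dess–Martin periodinane, NaHCO3, CH2Cl2, 0 °C
Reagents that add atoms: none
Why: Oxidation of both primary alcohols; the TBS and DTBS ethers are inert.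

**Step 13**
Reactants: 16
Product: 17 2H-pyran lactol (O2–C3=C4–C5=C6 diene, C1–OH)
Conditions: PPTS (cat.), CH2Cl2, rt
Reagents that add atoms: none
Why: Mild acid-promoted dienolisation of the enal (C6 γ-H) and hemiacetalisation onto the C1 aldehyde, as in iridoid biosynthesis. C9 equilibrates to the trans arrangement. C1 is an anomeric mixture.

**Step 14**
Reactants: 17
Product: 18 C1-isovalerate acylal
Conditions: isovaleryl chloride, pyridine, DMAP (cat.), CH2Cl2, –20 → 0 °C
Reagents that add atoms: isovaleryl chloride, CC(C)CC(=O)Cl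
Why: Acylation of the lactol under equilibrating conditions (ring–chain tautomerism) gives the anomeric acylal with OiVal trans to C8; the only free OH is C1.

**Step 15**
Reactants: 18
Product: 19 C7-OH/C11-OH diol
Conditions: HF·pyridine, pyridine, THF, 0 °C
Reagents that add atoms: none
Why: Both TBS ethers (C7 secondary, C11 primary) cleave faster than the hindered DTBS group. Pyridine buffers the acylal and dienyl ether.

**Step 16**
Reactants: 19
Product: 20 C11 acetate
Conditions: Ac2O (1.05 equiv), pyridine, DMAP (cat.), CH2Cl2, –20 °C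
Reagents that add atoms: acetic anhydride, CC(=O)OC(C)=O
Why: The primary allylic C11-OH is far more reactive than the secondary C7-OH, which sits next to the quaternary C8.

**Step 17**
Reactants: 20
Product: 21 C7 isovalerate
Conditions: isovaleryl chloride (3 equiv), pyridine, DMAP, CH2Cl2, 0 °C → rt
Reagents that add atoms: isovaleryl chloride, CC(C)CC(=O)Cl
Why: Acylation of the last free OH (C8 and C10 are masked by DTBS); the C7 configuration is retained.

**Step 18**
Reactants: 21
Product: 22 target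
Conditions: HF·pyridine, pyridine, THF, rt
Reagents that add atoms: none
Why: Fluoride cleavage of the silylene releases the tertiary C8-OH and the primary C10-OH; the esters and the acylal are retained.

## Compound list
1 | (S)-4-(tert-butyldimethylsilyloxy)cyclopent-2-en-1-one | O=C1C[C@H](O[Si](C)(C)C(C)(C)C)C=C1 | starting material
2 | (S)-4-OTBS-2-iodocyclopent-2-en-1-one | O=C1C[C@H](O[Si](C)(C)C(C)(C)C)C=C1I | intermediate
3 | tributyl[(4-methoxybenzyloxy)methyl]stannane | CCCC[Sn](CCCC)(CCCC)COCc1ccc(OC)cc1 | starting material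
4 | (S)-4-OTBS-2-(PMB-oxymethyl)cyclopent-2-en-1-one | O=C1C[C@H](O[Si](C)(C)C(C)(C)C)C=C1COCc1ccc(OC)cc1 | intermediate
5 | (isopropoxydimethylsilyl)methylmagnesium chloride | CC(C)O[Si](C)(C)C[Mg]Cl | starting material
6 | TMS enol ether of the C8-silylmethyl adduct (C8 trans to C7–O) | C[Si](C)(C)OC1=C(COCc2ccc(OC)cc2)[C@H](C[Si](C)(C)OC(C)C)[C@@H](O[Si](C)(C)C(C)(C)C)C1 | intermediate
7 | tetrasubstituted enone (7S) | O=C1C[C@H](O[Si](C)(C)C(C)(C)C)C(C[Si](C)(C)OC(C)C)=C1COCc1ccc(OC)cc1 | intermediate
8 | 8,9-epoxy ketone (O anti to C7–O) | O=C1C[C@H](O[Si](C)(C)C(C)(C)C)[C@@]2(C[Si](C)(C)OC(C)C)O[C@@]12COCc1ccc(OC)cc1 | intermediate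
9 | β-hydroxy ketone (8-OH α, 10-CH2Si β, 9-H β) | O=C1C[C@H](O[Si](C)(C)C(C)(C)C)[C@](O)(C[Si](C)(C)OC(C)C)[C@H]1COCc1ccc(OC)cc1 | intermediate
10 | C8/C10 diol | O=C1C[C@H](O[Si](C)(C)C(C)(C)C)[C@](O)(CO)[C@H]1COCc1ccc(OC)cc1 | intermediate
11 | DTBS-protected diol | O=C1C[C@H](O[Si](C)(C)C(C)(C)C)[C@]2(CO[Si](C(C)(C)C)(C(C)(C)C)O2)[C@H]1COCc1ccc(OC)cc1 | intermediate
12 | ethyl 2-(diethoxyphosphoryl)-3-(TBSO)propanoate | CCOC(=O)C(CO[Si](C)(C)C(C)(C)C)P(=O)(OCC)OCC | starting material
13 | enoate C5=C4 (E/Z mixture) | CCOC(=O)C(CO[Si](C)(C)C(C)(C)C)=C1C[C@H](O[Si](C)(C)C(C)(C)C)[C@]2(CO[Si](C(C)(C)C)(C(C)(C)C)O2)[C@H]1COCc1ccc(OC)cc1 | intermediate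
14 | C1 primary alcohol | CCOC(=O)C(CO[Si](C)(C)C(C)(C)C)=C1C[C@H](O[Si](C)(C)C(C)(C)C)[C@]2(CO[Si](C(C)(C)C)(C(C)(C)C)O2)[C@H]1CO | intermediate
15 | diol (C1-OH, C3-OH) | OCC(CO[Si](C)(C)C(C)(C)C)=C1C[C@H](O[Si](C)(C)C(C)(C)C)[C@]2(CO[Si](C(C)(C)C)(C(C)(C)C)O2)[C@H]1CO | intermediate
16 | dialdehyde | O=CC(CO[Si](C)(C)C(C)(C)C)=C1C[C@H](O[Si](C)(C)C(C)(C)C)[C@]2(CO[Si](C(C)(C)C)(C(C)(C)C)O2)[C@H]1C=O | intermediate
17 | lactol (C1 anomeric mixture) | OC1OC=C(CO[Si](C)(C)C(C)(C)C)C2=C[C@H](O[Si](C)(C)C(C)(C)C)[C@]3(CO[Si](C(C)(C)C)(C(C)(C)C)O3)[C@@H]12 | intermediate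
18 | C1-isovalerate acylal, bis-TBS | CC(C)CC(=O)O[C@@H]1OC=C(CO[Si](C)(C)C(C)(C)C)C2=C[C@H](O[Si](C)(C)C(C)(C)C)[C@]3(CO[Si](C(C)(C)C)(C(C)(C)C)O3)[C@@H]12 | intermediate
19 | C7/C11 diol | CC(C)CC(=O)O[C@@H]1OC=C(CO)C2=C[C@H](O)[C@]3(CO[Si](C(C)(C)C)(C(C)(C)C)O3)[C@@H]12 | intermediate
20 | C11 acetate | CC(C)CC(=O)O[C@@H]1OC=C(COC(C)=O)C2=C[C@H](O)[C@]3(CO[Si](C(C)(C)C)(C(C)(C)C)O3)[C@@H]12 | intermediate
21 | C7 isovalerate, DTBS-protected | CC(C)CC(=O)O[C@@H]1OC=C(COC(C)=O)C2=C[C@H](OC(=O)CC(C)C)[C@]3(CO[Si](C(C)(C)C)(C(C)(C)C)O3)[C@@H]12 | intermediate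
22 | target | CC(=O)OCC1=CO[C@@H](OC(=O)CC(C)C)[C@H]2C1=C[C@H](OC(=O)CC(C)C)[C@]2(O)CO | target

## Totals
- Total steps: 18.
- Longest linear sequence: 18 (1 → 22).
- Building-block preparations run in parallel: 3 in one step, 12 in two steps.

## Three steps most likely to fail
1. **Step 9, HWE on the hindered, β-silyloxy C5 ketone.** It forms a tetrasubstituted alkene, risks E1cB loss of the C7 OTBS, and may give low E/Z control.
   *Fallback that changes the approach:* convert the ketone to its enol triflate (KHMDS, PhNTf2, –78 °C). Then do a Stille coupling with a preformed (Z)-β-alkoxyvinylstannane carrying C11, C4 and C3. That installs the C3=C4 enol ether directly. The pyran is then closed by transacetalisation with the C1 aldehyde, which avoids the dienal chemistry.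
2. **Step 13, dienolisation and oxa-cyclisation.** The enal geometry, ionisation of the allylic C7 OTBS, and sensitivity of the 2H-pyran lactol are all concerns.
   *Fallback that changes the approach:* oxidise C1 to the carboxylic acid (Pinnick) and close it onto the C3 aldehyde as the enol lactone. Then reduce the lactone to the lactol with LiAlH(OtBu)3 or DIBAL-H.
3. **Step 6, SmI2 opening and C9 equilibration.** It could go wrong by Peterson loss of the β-silyl alkoxide, by retro-aldol, or by the wrong C9 epimer.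
   *Fallback that changes the approach:* build C8 by Upjohn dihydroxylation of an exocyclic C8=C10 methylene (from the β-silyl enone by protodesilylation). OsO4 approaches anti to the C7 OTBS. Set C9 afterwards by thermodynamic equilibration of the C1 aldehyde stage.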